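Ring B is cut at C6–C7 and C9–C10 (labdane numbering), which divides the target into a ring A formyl acid and an acetoacetate carrying the dienyl side chain. The key step exploits the 1,3-relation of the C4 carboxyl and the C6 oxygen across C5: both are tied up as a temporary γ-lactone acylal beside the C5=C10 double bond, esterified by the β-keto acid. In one flask a Carroll [3,3] shift then delivers C9 to C10 anti to the C4 methyl (−CO2), and methoxide opens the resulting enol lactone to the C4 methyl ester and the C6 aldehyde, which closes ring B by aldol addition of the methyl ketone.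

Key step: step 10

Remark: atom labels C1–C20 follow labdane numbering (C4 bears the ester, C6 the acetoxy group, C8 the exocyclic methylene, C9 the side chain, C10 the angular methyl).
Remark: the cinchona catalyst of step 1 is chosen to deliver the S configuration at the quaternary carbon of 3.

Step 1
Reactants: 1 methyl 2-methyl-3-oxopentanoate; 2 acrolein (prop-2-enal)
Product: 3 methyl (2S)-2-methyl-3-oxo-2-(3-oxopropyl)pentanoate
Conditions: 9-O-(9-phenanthryl)cupreine or 9-O-(9-phenanthryl)cupreidine (10 mol%, pseudo-enantiomer chosen for the (S)-adduct), CH2Cl2, −25 °C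
Reagents that add atoms: none
Why: Organocatalytic asymmetric Michael addition, in which the quinuclidine nitrogen and the 6′-OH of the cinchona catalyst organise the enol of 1 and acrolein so that one enantioface is alkylated, setting the quaternary stereocentre (the future C4) as S.

Step 2
Reactants: 3 methyl (2S)-2-methyl-3-oxo-2-(3-oxopropyl)pentanoate
Product: 4 methyl (1S)-1,3-dimethyl-2-oxocyclohex-3-ene-1-carboxylate
Conditions: p-TsOH·H2O (cat.), toluene, reflux, Dean–Stark trap
Reagents that add atoms: none
Why: Acid-catalysed intramolecular aldol condensation (6-enolendo, the ring-closing half of a Robinson annulation), in which only the ethyl ketone CH2 can enolise toward the aldehyde and the quaternary centre cannot epimerise.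

Step 3
Reactants: 4 methyl (1S)-1,3-dimethyl-2-oxocyclohex-3-ene-1-carboxylate
Product: 6 methyl (1S)-1,3-dimethyl-2-(trifluoromethanesulfonyloxy)cyclohex-2-ene-1-carboxylate, via lithium enolate 5 (not isolated)
Conditions: LiBH(s-Bu)3, THF, −78 °C; then PhNTf2, −78 → 0 °C
Reagents that add atoms: N-phenyl-bis(trifluoromethanesulfonimide), O=S(=O)(N(c1ccccc1)S(=O)(=O)C(F)(F)F)C(F)(F)F
Why: Conjugate hydride reduction of the β-unsubstituted enone should give the tetrasubstituted enolate regiospecifically, and this is O-sulfonylated in the same flask (reductive enol triflate synthesis); no stereocentre is formed.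

Step 4
Reactants: 6 methyl (1S)-1,3-dimethyl-2-(trifluoromethanesulfonyloxy)cyclohex-2-ene-1-carboxylate
Product: 7 methyl (1S)-2-formyl-1,3-dimethylcyclohex-2-ene-1-carboxylate
Conditions: Pd(PPh3)4 (5 mol%), CO (1 atm), Bu3SnH (slow addition), THF, 50 °C
Reagents that add atoms: carbon monoxide, [C-]#[O+]
Why: Palladium-catalysed reductive carbonylation (Stille formylation), in which oxidative addition of the vinyl triflate to zerovalent palladium, CO insertion and hydride transfer from tin should give the enal and so introduce C6.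

Step 5
Reactants: 7 methyl (1S)-2-formyl-1,3-dimethylcyclohex-2-ene-1-carboxylate
Product: 8 (7aS)-3-hydroxy-4,7a-dimethyl-5,6,7,7a-tetrahydro-2-benzofuran-1(3H)-one (both C3 epimers)
Conditions: LiOH, THF–H2O, 20 °C; then 1 M HCl to pH 2
Reagents that add atoms: water, O
Why: Ester hydrolysis assisted by the neighbouring formyl group (its hydrate anion attacks the ester), followed by ring–chain tautomerism of the formyl acid to the hydroxy lactone as with 2-formylbenzoic acid; the hemiacetal carbon forms as an equilibrating mixture.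

Step 6
Reactants: 9 (2E)-3-methylpent-2-en-4-yn-1-ol
Product: 10 (2E)-3-methylpenta-2,4-dien-1-ol
Conditions: H2 (1 atm), Pd on CaCO3 poisoned with Pb(OAc)2 (Lindlar catalyst), quinoline, EtOAc, 20 °C
Reagents that add atoms: none
Why: Lindlar semi-hydrogenation should stop at the terminal alkene and leave the E trisubstituted double bond untouched.

Step 7
Reactants: 10 (2E)-3-methylpenta-2,4-dien-1-ol
Product: 11 (3E)-5-bromo-3-methylpenta-1,3-diene
Conditions: PBr3, Et2O, −10 °C
Reagents that add atoms: phosphorus tribromide, BrP(Br)Br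
Why: SN2 bromination of the primary allylic alcohol; the conjugated primary bromide is also the more stable allylic isomer, so the E geometry should be kept.

Step 8
Reactants: 8 (7aS)-3-hydroxy-4,7a-dimethyl-5,6,7,7a-tetrahydro-2-benzofuran-1(3H)-one; 12 diketene (4-methylideneoxetan-2-one)
Product: 13 (3S,7aS)-4,7a-dimethyl-1-oxo-1,3,5,6,7,7a-hexahydro-2-benzofuran-3-yl 3-oxobutanoate
Conditions: DMAP (cat.), CH2Cl2, 0 °C
Reagents that add atoms: none
Why: DMAP-catalysed acetoacetylation of the hemiacetal hydroxyl by diketene; the epimers of 8 interconvert through the open formyl acid and the hydroxyl anti to the angular methyl should react preferentially, setting the acylal stereocentre as 3S (a minor anomer would be removed by chromatography).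

Step 9
Reactants: 13 (3S,7aS)-4,7a-dimethyl-1-oxo-1,3,5,6,7,7a-hexahydro-2-benzofuran-3-yl 3-oxobutanoate; 11 (3E)-5-bromo-3-methylpenta-1,3-diene
Product: 14 (3S,7aS)-4,7a-dimethyl-1-oxo-1,3,5,6,7,7a-hexahydro-2-benzofuran-3-yl (4E)-2-acetyl-5-methylhepta-4,6-dienoate (both epimers at the acyl α-carbon)
Conditions: K2CO3, acetone, 20 °C
Reagents that add atoms: none
Why: Acetoacetic ester alkylation, in which the soft potassium enolate is C-allylated (SN2) by the primary allylic bromide under conditions mild enough for the acylal; the new α-stereocentre is inconsequential.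

Step 10
Reactants: 14 (3S,7aS)-4,7a-dimethyl-1-oxo-1,3,5,6,7,7a-hexahydro-2-benzofuran-3-yl (4E)-2-acetyl-5-methylhepta-4,6-dienoate
Product: 18 methyl (1S,4aR,5S,8R,8aS)-8-hydroxy-1,4a-dimethyl-5-[(2E)-3-methylpenta-2,4-dien-1-yl]-6-oxodecahydronaphthalene-1-carboxylate, via β-keto acid 15 (not isolated), via enol lactone 16 (not isolated), via keto aldehyde 17 (not isolated)
Conditions: xylene, 140 °C; then cool, MeOH, K2CO3 (0.2 equiv), 0 → 20 °C
Reagents that add atoms: methanol, CO
Why: Proposed new method: heat should enolise the β-keto ester toward the ester carbonyl, and the resulting ketene hemiacetal should undergo a suprafacial chair [3,3] shift across the O–C6–C5=C10 allyl unit (a Carroll rearrangement run on a 1-acyloxyallyl ester, whose second oxygen on C6 weakens the breaking C–O bond as in Claisen rearrangements of 4-alkoxyallyl vinyl ethers), forming C9–C10 and, after loss of CO2 from β-keto acid 15, enol lactone 16. Methoxide then opens the enol lactone to the C4 methyl ester and the C6 aldehyde (17), and the methyl ketone enolate closes ring B by a 6-(enolendo)-exo-trig aldol addition that forms C6–C7. The closest known reactions are the Carroll rearrangement of allyl acetoacetates and the aldol ring closure of 1,5-keto aldehydes in Robinson annulations. C10 is fixed by chirality transfer from the acylal carbon, whose acyloxy group lies anti to the axial-like C4 methyl of the rigid lactone, so that C9 arrives on that face (the other anomer can revert to 8 and the acylketene and re-enter). C5, C6 and C9 can equilibrate under the basic conditions (enolisation, reversible aldol) and should settle in the trans-decalin with equatorial hydroxyl and side chain, because an axial 6-OH would face both axial methyl groups. The step needs [3,3] rather than dissociative [1,3] recombination, and aldol addition rather than dehydration or retro-Michael cleavage, which the non-polar thermal stage and the cold, catalytic-base stage should secure.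

Step 11
Reactants: 18 methyl (1S,4aR,5S,8R,8aS)-8-hydroxy-1,4a-dimethyl-5-[(2E)-3-methylpenta-2,4-dien-1-yl]-6-oxodecahydronaphthalene-1-carboxylate
Product: 19 methyl (1S,4aR,5S,8R,8aS)-8-(acetyloxy)-1,4a-dimethyl-5-[(2E)-3-methylpenta-2,4-dien-1-yl]-6-oxodecahydronaphthalene-1-carboxylate
Conditions: Ac2O, pyridine, DMAP (cat.), CH2Cl2, 0 °C
Reagents that add atoms: acetic anhydride, CC(=O)OC(C)=O
Why: DMAP-catalysed acetylation of the equatorial secondary alcohol, run cold to avoid β-elimination and at once to prevent lactonisation onto the C4 ester.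

Step 12
Reactants: 19 methyl (1S,4aR,5S,8R,8aS)-8-(acetyloxy)-1,4a-dimethyl-5-[(2E)-3-methylpenta-2,4-dien-1-yl]-6-oxodecahydronaphthalene-1-carboxylate
Product: 20 methyl (1S,4aS,5R,8R,8aS)-8-(acetyloxy)-1,4a-dimethyl-6-methylidene-5-[(2E)-3-methylpenta-2,4-dien-1-yl]decahydronaphthalene-1-carboxylate (CNP0212193.1)
Conditions: Zn, CH2Br2, TiCl4, THF–CH2Cl2, 0 → 20 °C
Reagents that add atoms: dibromomethane, BrCBr
Why: Lombardo–Takai methylenation (a titanium methylidene from CH2Br2, Zn and TiCl4) is non-basic, so the enolisable β-acetoxy ketone should be converted into the exocyclic methylene without epimerisation at C9, loss of acetate or attack on the esters.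

Compound list
1 | methyl 2-methyl-3-oxopentanoate | CCC(=O)C(C)C(=O)OC | starting material
2 | acrolein (prop-2-enal) | C=CC=O | starting material
3 | methyl (2S)-2-methyl-3-oxo-2-(3-oxopropyl)pentanoate | O=CCC[C@](C(=O)CC)(C)C(=O)OC | intermediate
4 | methyl (1S)-1,3-dimethyl-2-oxocyclohex-3-ene-1-carboxylate | CC1=CCC[C@](C)(C(=O)OC)C1=O | intermediate
5 | lithium (6S)-6-(methoxycarbonyl)-2,6-dimethylcyclohex-1-en-1-olate (lithium enolate) | [Li+].[O-]C1=C(C)CCC[C@]1(C)C(=O)OC | intermediate
6 | methyl (1S)-1,3-dimethyl-2-(trifluoromethanesulfonyloxy)cyclohex-2-ene-1-carboxylate | FC(F)(F)S(=O)(=O)OC1=C(C)CCC[C@]1(C)C(=O)OC | intermediate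
7 | methyl (1S)-2-formyl-1,3-dimethylcyclohex-2-ene-1-carboxylate | O=CC1=C(C)CCC[C@]1(C)C(=O)OC | intermediate
8 | (7aS)-3-hydroxy-4,7a-dimethyl-5,6,7,7a-tetrahydro-2-benzofuran-1(3H)-one (both C3 epimers) | CC1=C2C(O)OC(=O)[C@@]2(C)CCC1 | intermediate
9 | (2E)-3-methylpent-2-en-4-yn-1-ol | C#C/C(C)=C/CO | starting material
10 | (2E)-3-methylpenta-2,4-dien-1-ol | C=C/C(C)=C/CO | intermediate
11 | (3E)-5-bromo-3-methylpenta-1,3-diene | C=C/C(C)=C/CBr | intermediate
12 | diketene (4-methylideneoxetan-2-one) | C=C1CC(=O)O1 | starting material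
13 | (3S,7aS)-4,7a-dimethyl-1-oxo-1,3,5,6,7,7a-hexahydro-2-benzofuran-3-yl 3-oxobutanoate | CC1=C2[C@@H](OC(=O)CC(C)=O)OC(=O)[C@@]2(C)CCC1 | intermediate
14 | (3S,7aS)-4,7a-dimethyl-1-oxo-1,3,5,6,7,7a-hexahydro-2-benzofuran-3-yl (4E)-2-acetyl-5-methylhepta-4,6-dienoate (both epimers at the acyl α-carbon) | CC1=C2[C@@H](OC(=O)C(C/C=C(C)/C=C)C(C)=O)OC(=O)[C@@]2(C)CCC1 | intermediate
15 | (4E)-2-acetyl-2-[(4R,7aS)-4,7a-dimethyl-1-oxo-1,4,5,6,7,7a-hexahydro-2-benzofuran-4-yl]-5-methylhepta-4,6-dienoic acid (β-keto acid; configuration at C2 lost on decarboxylation) | C=C/C(C)=C/CC(C(C)=O)(C(=O)O)[C@]1(C)CCC[C@]2(C)C(=O)OC=C12 | intermediate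
16 | (4S,7aS)-4,7a-dimethyl-4-[(5E)-6-methyl-2-oxoocta-5,7-dien-3-yl]-5,6,7,7a-tetrahydro-2-benzofuran-1(4H)-one (enol lactone; both epimers at the side-chain carbon) | C=C/C(C)=C/CC(C(C)=O)[C@]1(C)CCC[C@]2(C)C(=O)OC=C12 | intermediate
17 | methyl (1S,3R)-2-formyl-1,3-dimethyl-3-[(5E)-6-methyl-2-oxoocta-5,7-dien-3-yl]cyclohexane-1-carboxylate (keto aldehyde; epimers at C2 and at the side-chain carbon) | C=C/C(C)=C/CC(C(C)=O)[C@]1(C)CCC[C@](C)(C(=O)OC)C1C=O | intermediate
18 | methyl (1S,4aR,5S,8R,8aS)-8-hydroxy-1,4a-dimethyl-5-[(2E)-3-methylpenta-2,4-dien-1-yl]-6-oxodecahydronaphthalene-1-carboxylate | C=C/C(C)=C/C[C@@H]1C(=O)C[C@@H](O)[C@H]2[C@@]1(C)CCC[C@]2(C)C(=O)OC | intermediate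
19 | methyl (1S,4aR,5S,8R,8aS)-8-(acetyloxy)-1,4a-dimethyl-5-[(2E)-3-methylpenta-2,4-dien-1-yl]-6-oxodecahydronaphthalene-1-carboxylate | C=C/C(C)=C/C[C@@H]1C(=O)C[C@@H](OC(C)=O)[C@H]2[C@@]1(C)CCC[C@]2(C)C(=O)OC | intermediate
20 | methyl (1S,4aS,5R,8R,8aS)-8-(acetyloxy)-1,4a-dimethyl-6-methylidene-5-[(2E)-3-methylpenta-2,4-dien-1-yl]decahydronaphthalene-1-carboxylate | C=C/C(C)=C/C[C@@H]1C(=C)C[C@@H](OC(C)=O)[C@H]2[C@@]1(C)CCC[C@]2(C)C(=O)OC | target

Total step count: 12. Longest linear sequence: 10 steps (steps 1–5 and 8–12).

Steps most likely to fail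

1. Step 10 (Proposed new method). The sigmatropic shift has to join two fully substituted carbons and may be outrun by fragmentation of the acylal into the acylketene and 8, or by dissociative recombination at C6. In the basic stage, dehydration of the aldol, relactonisation followed by β-elimination, or retro-Michael cleavage may drain material, and equilibration at C9 may stay incomplete.

2. Step 4. The tin hydride may reduce the vinyl triflate to the alkene before CO insertion, and oxidative addition at the crowded tetrasubstituted position may be slow. The fallback sets out from 6 and comes back at 7: Stille coupling with tributyl(vinyl)tin (Pd(PPh3)4, LiCl, THF, reflux) should give methyl (1S)-2-ethenyl-1,3-dimethylcyclohex-2-ene-1-carboxylate F1, whose unhindered terminal double bond is cleaved selectively by OsO4 (cat.)/NaIO4 to the aldehyde 7.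

3. Step 12. Methylenation of the crowded ketone may be slow, and during a long exposure to the Lewis acidic reagent acetic acid may be lost to give the enone. The fallback sets out from 19 and comes back at 20 by a Peterson olefination: the organocerium reagent from Me3SiCH2Li and CeCl3 (THF, −78 °C) should add to the ketone in preference to the esters and give methyl (1S,4aR,5S,8R,8aS)-8-(acetyloxy)-6-hydroxy-1,4a-dimethyl-5-[(2E)-3-methylpenta-2,4-dien-1-yl]-6-[(trimethylsilyl)methyl]decahydronaphthalene-1-carboxylate F2 (either C6 epimer), and acid-induced elimination (BF3·OEt2, CH2Cl2, 0 °C) then forms the exocyclic methylene of 20.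

Further compounds
F1 | step 4 | methyl (1S)-2-ethenyl-1,3-dimethylcyclohex-2-ene-1-carboxylate | C=CC1=C(C)CCC[C@]1(C)C(=O)OC
F2 | step 12 | methyl (1S,4aR,5S,8R,8aS)-8-(acetyloxy)-6-hydroxy-1,4a-dimethyl-5-[(2E)-3-methylpenta-2,4-dien-1-yl]-6-[(trimethylsilyl)methyl]decahydronaphthalene-1-carboxylate (C6 epimers) | C=C/C(C)=C/C[C@@H]1C(O)(C[Si](C)(C)C)C[C@@H](OC(C)=O)[C@H]2[C@@]1(C)CCC[C@]2(C)C(=O)OC
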